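## Retrosynthetic overview

- The last operations are fluoride cleavage of a 3'-O-TIPS group and, before it, loss of H2 across C5–C6 of a 5,6-dihydrochromen-4-one. Ring A therefore becomes aromatic only after ring C exists.
- The strategy rests on ring A: the pyranone oxygen O1 (on C8a) and the prenylated oxygen on C7 are meta to each other, and C4a is the neighbour of C8a. This O–C8a–C8–C7–O array with a flanking CH2 is cyclohexane-1,3-dione. Its mono-prenyl enol ether already carries the C7 substituent, and its only kinetic enolate position is the future C4a.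
- The key disconnection opens ring C at C4–C4a (C-acylation of that enolate) and at O1–C2 (the ring enol oxygen replaces OMe). The partner is a 2-aryl-3-methoxyacryloyl chloride that brings ring B, C2, C3 and C4.
- The acid chloride comes from homoisovanillic acid through a tert-butyl ester, formylation with methyl formate and O-methylation. The ester is acid-cleavable because the aryl TIPS ether would not survive saponification of a hindered β-methoxyacrylate. The enol ether comes from 3-chlorocyclohexenone and sodium prenoxide, which excludes C2-alkylation and acid.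
- Ring order: B is bought aromatic, A is bought as a carbocycle, C is closed in step 9, and A is aromatised in step 10.

Key step: step 9

Remark: the target has no stereocentre and no stereogenic double bond, so it is achiral and no enantioselective step is needed.
Abbreviations: prenyl = 3-methylbut-2-en-1-yl; TIPS = triisopropylsilyl.

## Route

Step 1
Reactants: 1 cyclohexane-1,3-dione
Product: 2 3-chlorocyclohex-2-en-1-one
Conditions: (COCl)2 (1.1 equiv), DMF (cat.), CH2Cl2, 0 °C → rt
Reagents that add atoms: oxalyl chloride, O=C(Cl)C(=O)Cl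
Why: Vilsmeier-type activation of the enol oxygen followed by chloride addition–elimination is the standard conversion of a cyclic 1,3-dione into its β-chloroenone, and the symmetric dione can give only one product.

Step 2
Reactants: 2 3-chlorocyclohex-2-en-1-one; 3 prenyl alcohol (3-methylbut-2-en-1-ol)
Product: 5 3-(prenyloxy)cyclohex-2-en-1-one, via sodium prenoxide 4 (not isolated)
Conditions: 3 (1.1 equiv), NaH (1.1 equiv), THF, 0 °C; then 2, 0 °C → rt
Reagents that add atoms: none
Why: The alkoxide adds to the β-carbon of the chloroenone and expels chloride (vinylogous acyl substitution), so the prenyl group can only end on oxygen, without the C2-alkylation that prenyl halides give with the dione and without acid that would ionise prenyl alcohol.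

Step 3
Reactants: 6 homoisovanillic acid (3-hydroxy-4-methoxyphenylacetic acid)
Product: 7 tert-butyl 2-(3-hydroxy-4-methoxyphenyl)acetate
Conditions: Cl3CC(=NH)Ot-Bu (2 equiv), THF–cyclohexane, rt
Reagents that add atoms: tert-butyl 2,2,2-trichloroacetimidate, CC(C)(C)OC(=N)C(Cl)(Cl)Cl
Why: In this imidate esterification the carboxylic acid itself protonates the trichloroacetimidate and captures the tert-butyl group, whereas the much less acidic phenol does not activate the reagent without a Lewis acid.

Step 4
Reactants: 7 tert-butyl 2-(3-hydroxy-4-methoxyphenyl)acetate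
Product: 8 tert-butyl 2-(4-methoxy-3-triisopropylsilyloxyphenyl)acetate
Conditions: TIPSCl (1.2 equiv), imidazole (2.5 equiv), DMF, rt
Reagents that add atoms: triisopropylsilyl chloride, CC(C)[Si](Cl)(C(C)C)C(C)C
Why: This is a standard imidazole-promoted silylation of a phenol, and the aryl TIPS ether tolerates LDA at low temperature, TFA, oxalyl chloride and DDQ and later leaves with fluoride without touching the prenyl ether.

Step 5
Reactants: 8 tert-butyl 2-(4-methoxy-3-triisopropylsilyloxyphenyl)acetate; 9 methyl formate
Product: 11 tert-butyl (Z)-3-hydroxy-2-(4-methoxy-3-triisopropylsilyloxyphenyl)acrylate (H-bonded enol of the α-formyl ester), via lithium ester enolate 10 (not isolated)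
Conditions: LDA (1.2 equiv), THF, −78 °C; HCO2Me (5 equiv), −78 → 0 °C; AcOH quench
Reagents that add atoms: none
Why: This is a crossed Claisen condensation (α-formylation) of a preformed ester enolate with a non-enolisable formate, in which the bulky tert-butyl ester resists self-condensation and transesterification and the methoxide released is consumed at once by the acidic product, which spares the silyl ether.

Step 6
Reactants: 11 tert-butyl (Z)-3-hydroxy-2-(4-methoxy-3-triisopropylsilyloxyphenyl)acrylate
Product: 12 tert-butyl (E)-3-methoxy-2-(4-methoxy-3-triisopropylsilyloxyphenyl)acrylate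
Conditions: Me2SO4 (1.2 equiv), K2CO3 (1.5 equiv), DMF, 0 °C → rt
Reagents that add atoms: dimethyl sulfate, COS(=O)(=O)OC
Why: O-alkylation of the stabilised potassium enolate with the hard electrophile dimethyl sulfate in a dipolar aprotic solvent is the standard route to β-methoxyacrylates and should favour the (E)-isomer, whose geometry is in any case erased in step 9.

Step 7
Reactants: 12 tert-butyl (E)-3-methoxy-2-(4-methoxy-3-triisopropylsilyloxyphenyl)acrylate
Product: 13 (E)-3-methoxy-2-(4-methoxy-3-triisopropylsilyloxyphenyl)acrylic acid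
Conditions: TFA–CH2Cl2 (1:4), anhydrous, 0 °C → rt
Reagents that add atoms: none
Why: Acidolysis of the tert-butyl ester (E1 loss of isobutene) needs neither hydroxide nor water, so the base-labile but acid-robust aryl TIPS ether and the push–pull enol ether (a vinylogous carbonate) should both persist.

Step 8
Reactants: 13 (E)-3-methoxy-2-(4-methoxy-3-triisopropylsilyloxyphenyl)acrylic acid
Product: 14 (E)-3-methoxy-2-(4-methoxy-3-triisopropylsilyloxyphenyl)acryloyl chloride
Conditions: (COCl)2 (1.5 equiv), DMF (cat.), CH2Cl2, 0 °C → rt; concentrated and used crude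
Reagents that add atoms: oxalyl chloride, O=C(Cl)C(=O)Cl
Why: This is a Vilsmeier-catalysed acid chloride formation on an acid without an α-hydrogen, so no ketene can arise, and β-methoxyacryloyl chlorides are a known class of isolable reagents.

Step 9
Reactants: 5 3-(prenyloxy)cyclohex-2-en-1-one; 14 (E)-3-methoxy-2-(4-methoxy-3-triisopropylsilyloxyphenyl)acryloyl chloride
Product: 17 3-(4-methoxy-3-triisopropylsilyloxyphenyl)-7-(prenyloxy)-5,6-dihydrochromen-4-one, via lithium dienolate 15 (not isolated), via open-chain enol 16 (not isolated)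
Conditions: 5 (2.2 equiv) added to LDA (2.1 equiv), THF, −78 °C; 14 (1.0 equiv) in THF, −78 → −20 °C; AcOH (10 equiv), → 40 °C (or crude 16, PPTS cat., 4 Å MS, CH2Cl2, rt)
Reagents that add atoms: none
Why: LDA removes a proton from the α′-methylene of 5 (C6, the future C4a) under kinetic control, and the cross-conjugated dienolate 15 attacks the carbonyl carbon of 14 to form C4–C4a; the acidic product is stored as its lithium diketonate by a second equivalent of 15 rather than by free LDA, which would consume 14 as an amide, and the 5 regenerated in this way is recovered. The diketonate is too stabilised to close, so acetic acid releases the enol 16, whose ring enol oxygen (future O1) adds to the methoxy-bearing carbon (future C2) and methanol is expelled, which forms O1–C2 and closes ring C in a 6-endo-trig conjugate addition–elimination. The closest known reaction types are the α′-acylation of kinetic 3-alkoxyenone enolates (Stork–Danheiser enolates) and the γ-pyranone annulation of ketone enolates with β-methoxyacryloyl chlorides. No stereocentre is created, and the alkene geometry of 14 is lost at the tetrahedral C2 intermediate, so both geometric isomers converge on 17. The step needs α′- over γ-deprotonation (secured by LDA at −78 °C with the ketone added to the base), C- over O-acylation (lithium counter-ion in THF without polar additive, and any enol ester formed still acylates the excess 15 and drains into the diketonate) and attack at the acyl rather than the β-carbon (the acid chloride is by far the more reactive site, and 14 has no α-hydrogen, so no ketene forms). Closure under weak acid at or below 40 °C keeps free methoxide away from the C7 vinylogous ester and the silyl ether and stays well under the temperature at which the allyl vinyl ether unit would undergo Claisen rearrangement.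

Step 10
Reactants: 17 3-(4-methoxy-3-triisopropylsilyloxyphenyl)-7-(prenyloxy)-5,6-dihydrochromen-4-one
Product: 18 3-(4-methoxy-3-triisopropylsilyloxyphenyl)-7-(prenyloxy)chromen-4-one
Conditions: DDQ (1.05 equiv), anhydrous toluene, 0 °C → rt, short contact; filtration through basic alumina
Reagents that add atoms: none
Why: In this DDQ dehydrogenation, hydride abstraction from C5 gives a cation delocalised onto C8a (bearing O1) and C7 (bearing the prenyloxy oxygen), that is the C6-protonated arene, which loses a proton to aromatise, and this should be far faster than attack on the prenyl ether, whose DDQ cleavage needs water and an electron-rich ether oxygen.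

Step 11
Reactants: 18 3-(4-methoxy-3-triisopropylsilyloxyphenyl)-7-(prenyloxy)chromen-4-one
Product: 19 7-prenyloxy-3'-hydroxy-4'-methoxyisoflavone
Conditions: TBAF (1.1 equiv), AcOH (1.1 equiv), THF, 0 °C
Reagents that add atoms: none
Why: This is a fluoride-induced cleavage of the aryl silyl ether driven by the Si–F bond, in which acetic acid protonates the phenoxide and keeps basic fluoride from adding to C2 of the isoflavone, and the prenyl ether is inert.

## Compound list

1 | cyclohexane-1,3-dione | O=C1CCCC(=O)C1 | starting material
2 | 3-chlorocyclohex-2-en-1-one | O=C1C=C(Cl)CCC1 | intermediate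
3 | prenyl alcohol (3-methylbut-2-en-1-ol) | CC(C)=CCO | starting material
4 | sodium prenoxide | [Na+].[O-]CC=C(C)C | intermediate
5 | 3-(prenyloxy)cyclohex-2-en-1-one | CC(C)=CCOC1=CC(=O)CCC1 | intermediate
6 | homoisovanillic acid | COc1ccc(CC(=O)O)cc1O | starting material
7 | tert-butyl 2-(3-hydroxy-4-methoxyphenyl)acetate | COc1ccc(CC(=O)OC(C)(C)C)cc1O | intermediate
8 | tert-butyl 2-(4-methoxy-3-triisopropylsilyloxyphenyl)acetate | COc1ccc(CC(=O)OC(C)(C)C)cc1O[Si](C(C)C)(C(C)C)C(C)C | intermediate
9 | methyl formate | COC=O | starting material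
10 | lithium enolate of 8 (geometry not defined) | [Li+].[O-]C(OC(C)(C)C)=Cc1ccc(OC)c(O[Si](C(C)C)(C(C)C)C(C)C)c1 | intermediate
11 | tert-butyl (Z)-3-hydroxy-2-(4-methoxy-3-triisopropylsilyloxyphenyl)acrylate | O/C=C(\C(=O)OC(C)(C)C)c1ccc(OC)c(O[Si](C(C)C)(C(C)C)C(C)C)c1 | intermediate
12 | tert-butyl (E)-3-methoxy-2-(4-methoxy-3-triisopropylsilyloxyphenyl)acrylate | CO/C=C(/C(=O)OC(C)(C)C)c1ccc(OC)c(O[Si](C(C)C)(C(C)C)C(C)C)c1 | intermediate
13 | (E)-3-methoxy-2-(4-methoxy-3-triisopropylsilyloxyphenyl)acrylic acid | CO/C=C(/C(=O)O)c1ccc(OC)c(O[Si](C(C)C)(C(C)C)C(C)C)c1 | intermediate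
14 | (E)-3-methoxy-2-(4-methoxy-3-triisopropylsilyloxyphenyl)acryloyl chloride | CO/C=C(/C(Cl)=O)c1ccc(OC)c(O[Si](C(C)C)(C(C)C)C(C)C)c1 | intermediate
15 | lithium 5-(prenyloxy)cyclohexa-1,5-dien-1-olate | [Li+].[O-]C1=CCCC(OCC=C(C)C)=C1 | intermediate
16 | (E)-1-[2-hydroxy-4-(prenyloxy)cyclohexa-1,3-dien-1-yl]-3-methoxy-2-(4-methoxy-3-triisopropylsilyloxyphenyl)prop-2-en-1-one (enol of the 6-acyl enone) | CO/C=C(/C(=O)C1=C(O)C=C(OCC=C(C)C)CC1)c1ccc(OC)c(O[Si](C(C)C)(C(C)C)C(C)C)c1 | intermediate
17 | 3-(4-methoxy-3-triisopropylsilyloxyphenyl)-7-(prenyloxy)-5,6-dihydrochromen-4-one | COc1ccc(C2=COC3=C(CCC(OCC=C(C)C)=C3)C2=O)cc1O[Si](C(C)C)(C(C)C)C(C)C | intermediate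
18 | 3-(4-methoxy-3-triisopropylsilyloxyphenyl)-7-(prenyloxy)chromen-4-one | COc1ccc(-c2coc3cc(OCC=C(C)C)ccc3c2=O)cc1O[Si](C(C)C)(C(C)C)C(C)C | intermediate
19 | 7-prenyloxy-3'-hydroxy-4'-methoxyisoflavone | COc1ccc(-c2coc3cc(OCC=C(C)C)ccc3c2=O)cc1O | target

## Step count and risks

Total step count: 11.
Longest linear sequence: 9 steps (6 → 19, steps 3–11). Steps 1–2 form the short convergent branch.

**1. Step 9.**
- What may go wrong: O-acylation or proton transfer in place of C-acylation, consumption of the acid chloride by diisopropylamine, sluggish ring closure, or exchange of the C7 prenyloxy group by the methanol released.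
- Fallback: it sets out from 8 and 5 and returns at 17. The C–C bond is made by an aldol addition, which has no O/C ambiguity, and C2 is inserted afterwards.
- DIBAL-H (toluene, −78 °C) should reduce 8 to 2-(4-methoxy-3-triisopropylsilyloxyphenyl)acetaldehyde F1.
- Addition of dienolate 15 (from 5 and LDA, THF, −78 °C) should give 6-[1-hydroxy-2-(4-methoxy-3-triisopropylsilyloxyphenyl)ethyl]-3-(prenyloxy)cyclohex-2-en-1-one F2. It forms as a diastereomer mixture, and both centres are erased later.
- Dess–Martin periodinane with NaHCO3 (CH2Cl2) should give the enolised diketone 6-[(4-methoxy-3-triisopropylsilyloxyphenyl)acetyl]-3-(prenyloxy)cyclohex-2-en-1-one F3.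
- DMF dimethyl acetal (toluene, 60 °C) should condense at the benzylic methylene to give the enaminone 3-(dimethylamino)-1-[2-hydroxy-4-(prenyloxy)cyclohexa-1,3-dien-1-yl]-2-(4-methoxy-3-triisopropylsilyloxyphenyl)prop-2-en-1-one F4. Its ring enol oxygen displaces dimethylamine and closes ring C to 17.

**2. Step 10.**
- What may go wrong: oxidative loss of the prenyl group, cycloaddition of DDQ to the ring A diene, or over-oxidation at the allylic positions.
- Fallback: it sets out from 17 and returns at 18. The prenyl group is taken off before the oxidation and put back afterwards.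
- Aqueous HCl (1 M) in THF at rt should hydrolyse the dienol ether to 3-(4-methoxy-3-triisopropylsilyloxyphenyl)-5,6,7,8-tetrahydrochromene-4,7-dione F5.
- DDQ in dioxane should dehydrogenate this to 7-hydroxy-3-(4-methoxy-3-triisopropylsilyloxyphenyl)chromen-4-one F6.
- Williamson etherification of the acidic 7-OH (prenyl bromide, K2CO3, acetone, rt) should give 18.

**3. Step 7.**
- What may go wrong: hydrolysis of the enol ether by adventitious water followed by decarboxylation, or tert-butylation of ring B by the cation released.
- Fallback: it sets out from 6 and returns at 13. The ester is exchanged for one that leaves under neutral hydrogenolysis, which β-methoxyacrylates are known to tolerate.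
- BnBr and KHCO3 in DMF should give benzyl 2-(3-hydroxy-4-methoxyphenyl)acetate F7.
- TIPSCl and imidazole should give benzyl 2-(4-methoxy-3-triisopropylsilyloxyphenyl)acetate F8.
- LDA followed by benzyl formate (THF, −78 °C; this formate avoids ester scrambling) should give benzyl (Z)-3-hydroxy-2-(4-methoxy-3-triisopropylsilyloxyphenyl)acrylate F9.
- Me2SO4 and K2CO3 should give benzyl (E)-3-methoxy-2-(4-methoxy-3-triisopropylsilyloxyphenyl)acrylate F10.
- H2 (1 atm) over Pd/C in EtOAc should release 13.

## Further compounds

F1 | step 9 | 2-(4-methoxy-3-triisopropylsilyloxyphenyl)acetaldehyde | COc1ccc(CC=O)cc1O[Si](C(C)C)(C(C)C)C(C)C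
F2 | step 9 | 6-[1-hydroxy-2-(4-methoxy-3-triisopropylsilyloxyphenyl)ethyl]-3-(prenyloxy)cyclohex-2-en-1-one (mixture of racemic diastereomers) | COc1ccc(CC(O)C2CCC(OCC=C(C)C)=CC2=O)cc1O[Si](C(C)C)(C(C)C)C(C)C
F3 | step 9 | 6-[(4-methoxy-3-triisopropylsilyloxyphenyl)acetyl]-3-(prenyloxy)cyclohex-2-en-1-one (drawn as ring enol) | COc1ccc(CC(=O)C2=C(O)C=C(OCC=C(C)C)CC2)cc1O[Si](C(C)C)(C(C)C)C(C)C
F4 | step 9 | 3-(dimethylamino)-1-[2-hydroxy-4-(prenyloxy)cyclohexa-1,3-dien-1-yl]-2-(4-methoxy-3-triisopropylsilyloxyphenyl)prop-2-en-1-one (geometry not defined) | CN(C)C=C(C(=O)C1=C(O)C=C(OCC=C(C)C)CC1)c1ccc(OC)c(O[Si](C(C)C)(C(C)C)C(C)C)c1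
F5 | step 10 | 3-(4-methoxy-3-triisopropylsilyloxyphenyl)-5,6,7,8-tetrahydrochromene-4,7-dione | COc1ccc(C2=COC3=C(CCC(=O)C3)C2=O)cc1O[Si](C(C)C)(C(C)C)C(C)C
F6 | step 10 | 7-hydroxy-3-(4-methoxy-3-triisopropylsilyloxyphenyl)chromen-4-one | COc1ccc(-c2coc3cc(O)ccc3c2=O)cc1O[Si](C(C)C)(C(C)C)C(C)C
F7 | step 7 | benzyl 2-(3-hydroxy-4-methoxyphenyl)acetate | COc1ccc(CC(=O)OCc2ccccc2)cc1O
F8 | step 7 | benzyl 2-(4-methoxy-3-triisopropylsilyloxyphenyl)acetate | COc1ccc(CC(=O)OCc2ccccc2)cc1O[Si](C(C)C)(C(C)C)C(C)C
F9 | step 7 | benzyl (Z)-3-hydroxy-2-(4-methoxy-3-triisopropylsilyloxyphenyl)acrylate | O/C=C(\C(=O)OCc1ccccc1)c1ccc(OC)c(O[Si](C(C)C)(C(C)C)C(C)C)c1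
F10 | step 7 | benzyl (E)-3-methoxy-2-(4-methoxy-3-triisopropylsilyloxyphenyl)acrylate | CO/C=C(/C(=O)OCc1ccccc1)c1ccc(OC)c(O[Si](C(C)C)(C(C)C)C(C)C)c1
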